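- Thursday's run ends at 78.7 % of Z and 22.0 % of D, and so the charge of G is accounted for within the scatter; Sunday's and Wednesday's runs end alike.

| flask | G | J | remark | time |
|---|---|---|---|---|
| Thursday's | 0.50 M | 0.90 M | run made earlier |  |
| Sunday's | 0.75 M | 0.90 M | run made earlier |  |
| Wednesday's | 1 M | 1.4 M | run made earlier |  |
| flask | 1.0 M | 0.900 M |  | 80 min |

| run | time / min | Z / % | D / % |
|---|---|---|---|
| Thursday's | 8.00 | 43.7 | 13.5 |
| Thursday's | 25.0 | 75.0 | 21.3 |
| Thursday's | 40.0 | 78.0 | 21.0 |
| Thursday's | 60.0 | 76.5 | 22.9 |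
| Thursday's | 90.0 | 78.7 | 22.0 |
| Sunday's | 8.00 | 45.1 | 14.5 |
| Sunday's | 15.0 | 65.4 | 19.7 |
| Sunday's | 25.0 | 75.6 | 21.1 |
| Sunday's | 50.0 | 77.4 | 23.2 |
| Sunday's | 90.0 | 78.2 | 22.8 |
| Wednesday's | 20.0 | 70.8 | 23.0 |
| Wednesday's | 40.0 | 77.3 | 21.7 |
| Wednesday's | 60.0 | 77.0 | 24.0 |
| Wednesday's | 80.0 | 77.5 | 23.3 |
| Wednesday's | 90.0 | 79.0 | 22.1 |

(scatter of a reading: 1 percentage point)

- amounts and yields of Z count X too
- given per volume of solution although it is solid: X
- on the list of suspects stand: G <-> Q; Q <-> E; E -> D; Q -> L; L -> Z; X <-> Z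

- share of Z in Z plus D at 80 s
- share of Z in Z plus D at 80 min

- Counting turnovers gives a bench rule: in these three runs, each G converted ends either as Z or as D.
- Pooling the last reading of each run gives 77.9 %. This is the branch share, the share of Z in Z plus D at the end of a run, a late selectivity.
- Thursday's run reads 78.2 % with 0.50 M of G, and Wednesday's run reads 78.1 % with 1 M of G and 1.4 M of J.
- The reckoning here therefore takes the branch share for the flask at 80 min. That is an extrapolation, because J to G in the flask is 0.900, less than Sunday's 1.20.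
- The rule needs finished turnover, and its border shows in a ratio: 80 s is 0.167 of the first time read on Thursday.
- At that first time, Thursday's and Sunday's readings pool to 76.0 %, lower than the branch share. The gap is 1.9 percentage points against a scatter of 1 point per reading, so it gives a direction and no number: the reckoning here puts the early share below 76.0 %.
- The forecast gives 70 % and 78 %, and of the early figure it says “This is very uncertain”.
- The flask gives 57.8 % at 80 s, lower than the pooled reading, and 77.3 % at 80 min.

    G ⇌ Q (K = 0.980, k = 0.00600 s⁻¹)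
    Q ⇌ E (K = 0.700, k = 0.00160 s⁻¹)
    E → D (k = 0.0840 s⁻¹)
    Q → L (k = 0.00530 s⁻¹)
    L → Z (k = 0.0140 s⁻¹)
    X ⇌ Z, rate k6*(cs6 - [Z]) while solid is left; crystals form when [Z] > cs6 (solubility = 17.0 mM, k = 0.150 s⁻¹)

- At 8.00 min the flask still held 22.6 % of G and 12.9 % of Q, with 5.86 % of L on the way to Z and 0.247 % of E on the way to D. By 40.0 min G was down to 0.188 % and Q to 0.107 %, with Z at 77.0 % and D at 22.6 %, while J stood at 100 % of its own charge. The neighbour flask with 2.5 M of G, at 0.360 equiv of J, ends at 77.3 % against the branch share 77.9 %.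

The readings come from a simulation for an exercise.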